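**Retrosynthetic overview**

1. The cyclopentenone is the only ring of the target and is made last, from an acyclic C20 chain. The C8–C12 bond is formed by conrotatory 4π closure of a 2-oxypentadienyl cation (carbons 8–12, oxygen on C9), the same bond and pericyclic event as in the coral allene oxide / oxidopentadienyl cation pathway. Here it is run on a 10-bromo-9,12-dioxo eicosanoid so that C12 emerges as the carbinol.
2. The enol ether needed at C8=C9 is the 2H-pyran valence tautomer of the (7Z)-dienone. Its retro-6π opening after ring closure fixes 7Z/5E, and a chiral Brønsted acid sets 12R.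
3. The cis-enedione comes from singlet-oxygen opening of a 2,5-disubstituted 3-bromofuran (a masked C9–C12 cis-enedione with bromine already on C10).
4. The furan comes from 2,3-dibromofuran by C5 alkylation with 1-bromooct-2-yne, a one-pot double Sonogashira coupling (ethynyltrimethylsilane, methyl (5E)-6-iodohex-5-enoate) and one double cis-semihydrogenation (7Z and 14Z).
5. Ring order: purchased furan (sacrificed), then transient 2H-pyran, then cyclopentenone.

Assumption: prostanoid numbering is used for positions (C1 = ester carbon, C20 = terminal methyl); the sense of induction in step 6 must be found by experiment, so the catalyst enantiomer that gives the (12R)-alcohol is used (written here as R).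

**Step 1**
Reactants: 1 2,3-dibromofuran; 2 1-bromooct-2-yne
Product: 4 2,3-dibromo-5-(oct-2-yn-1-yl)furan, via 4,5-dibromo-2-furyllithium 3 (not isolated)
Conditions: LiN(iPr)2 (1.05 equiv), THF, −78 °C, 30 min; then 2, DMPU, −78 → 0 °C
Reagents that add atoms: none
Why: Deprotonation occurs at C5, the only ring position that carries hydrogen next to oxygen, and the furyllithium displaces the primary propargylic bromide by SN2 without copper (directed lithiation–alkylation); no stereocentre is formed.

**Step 2**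
Reactants: 5 methyl hex-5-ynoate
Product: 7 methyl (5E)-6-iodohex-5-enoate, via (E)-alkenyl-Zr(Cl)Cp2 complex 6 (not isolated)
Conditions: Cp2Zr(H)Cl (1.2 equiv), THF, 23 °C; then I2, 0 °C
Reagents that add atoms: iodine, II
Why: Hydrozirconation adds Zr–H syn and anti-Markovnikov to the terminal alkyne much faster than it attacks the ester, and iodinolysis of the C–Zr bond goes with retention, which gives the E-vinyl iodide.

**Step 3**
Reactants: 7 methyl (5E)-6-iodohex-5-enoate; 8 ethynyltrimethylsilane; 4 2,3-dibromo-5-(oct-2-yn-1-yl)furan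
Product: 11 methyl (5E)-8-[3-bromo-5-(oct-2-yn-1-yl)furan-2-yl]oct-5-en-7-ynoate, via TMS-enyne ester 9 (not isolated), via terminal enyne ester 10 (not isolated)
Conditions: 7, 8 (1.05 equiv), PdCl2(PPh3)2 (3 mol%), CuI (5 mol%), Et3N, THF, 23 °C; then 4, CsF (2 equiv), MeOH, 50 °C
Reagents that add atoms: none
Why: Two Sonogashira couplings in one flask: the vinyl iodide couples first with retention of E geometry, fluoride then frees the alkyne, and zerovalent palladium inserts into the C2–Br bond next to the ring oxygen of 4 while the C3–Br bond stays (site-selective coupling of 2,3-dibromofurans).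

**Step 4**
Reactants: 11 methyl (5E)-8-[3-bromo-5-(oct-2-yn-1-yl)furan-2-yl]oct-5-en-7-ynoate
Product: 12 methyl (5E,7Z)-8-[3-bromo-5-[(2Z)-oct-2-en-1-yl]furan-2-yl]octa-5,7-dienoate
Conditions: H2 (1 atm, stopped at 2.0 equiv), Pd/CaCO3 poisoned with Pb(OAc)2, quinoline, EtOAc, 0 °C
Reagents that add atoms: none
Why: Lindlar semihydrogenation delivers H2 syn to both alkynes, which sets 7Z and 14Z in one operation, and the poisoned catalyst leaves the aryl bromide, the furan and the 5E alkene alone.

**Step 5**
Reactants: 12 methyl (5E,7Z)-8-[3-bromo-5-[(2Z)-oct-2-en-1-yl]furan-2-yl]octa-5,7-dienoate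
Product: 14 methyl (5E,7Z,10E,14Z)-10-bromo-9,12-dioxoicosa-5,7,10,14-tetraenoate, via furan endoperoxide 13 (not isolated)
Conditions: O2, methylene blue (0.5 mol%), red LED, CH2Cl2, −78 °C; then Me2S (1.5 equiv), −78 → −20 °C, dark; cold aqueous wash, used at once without chromatography
Reagents that add atoms: dioxygen, O=O
Why: Singlet oxygen adds [4+2] across C9/C12 of the 2,5-disubstituted furan far faster than it reacts with the skipped alkene or the (Z,E)-diene, and Me2S reduces the endoperoxide to the cis-enedione, whose C10=C11 geometry (C9 and C12 cis) is inherited from the ring (furan photooxygenation).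

**Step 6**
Reactants: 14 methyl (5E,7Z,10E,14Z)-10-bromo-9,12-dioxoicosa-5,7,10,14-tetraenoate
Product: 17 methyl (5E,7Z)-7-[(2R)-4-bromo-2-hydroxy-2-[(2Z)-oct-2-en-1-yl]-5-oxocyclopent-3-en-1-ylidene]hept-5-enoate (the target), via 2H-pyran tautomer 15 (not isolated), via cyclopenta[b]pyran 16 (not isolated)
Conditions: (R)-3,3'-bis(9-phenanthryl)-H8-BINOL N-triflylphosphoramide (5 mol%), 4 Å MS, CHCl3, −20 → 0 °C, dark
Reagents that add atoms: none
Why: Proposed new method: the (7Z)-dienone closes reversibly to its 2H-pyran tautomer 15 (thermal oxa-6π), whose enol ether carbon C8 and the acid-activated C12 ketone are the termini of a 1-hydroxy-4-alkoxypentadienyl cation that undergoes conrotatory 4π closure to the C8–C12 bond inside the chiral ion pair (the catalyst sits on the protonated carbonyl carbon that becomes the stereocentre and so sets 12R by torquoselectivity); loss of H8 gives 16, and retro-oxa-6π opening releases the dienone with C6 held cis to the C9 carbonyl (7Z) and the C5 substituent rotating outward (5E, any 5Z isomer re-enters the pyran equilibrium); the closest known reactions are the second stage of the Piancatelli rearrangement, the chiral N-triflylphosphoramide-catalysed Nazarov cyclisation of pyran-derived dienones, and the 2H-pyran/cis-dienone equilibrium.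

**Compound list**

1 | 2,3-dibromofuran | Brc1occc1Br | starting material
2 | 1-bromooct-2-yne | CCCCCC#CCBr | starting material
3 | 4,5-dibromo-2-furyllithium (4,5-dibromofuran-2-yllithium) | [Li]c1cc(Br)c(Br)o1 | intermediate
4 | 2,3-dibromo-5-(oct-2-yn-1-yl)furan | CCCCCC#CCc1cc(Br)c(Br)o1 | intermediate
5 | methyl hex-5-ynoate | C#CCCCC(=O)OC | starting material
6 | chlorobis(cyclopentadienyl)[(1E)-6-methoxy-6-oxohex-1-en-1-yl]zirconium, Cp2Zr(Cl)CH=CH(CH2)3CO2Me | COC(=O)CCC/C=C/[Zr](Cl)(C1C=CC=C1)C1C=CC=C1 | intermediate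
7 | methyl (5E)-6-iodohex-5-enoate | COC(=O)CCC/C=C/I | intermediate
8 | ethynyltrimethylsilane | C#C[Si](C)(C)C | starting material
9 | methyl (5E)-8-(trimethylsilyl)oct-5-en-7-ynoate | COC(=O)CCC/C=C/C#C[Si](C)(C)C | intermediate
10 | methyl (5E)-oct-5-en-7-ynoate | COC(=O)CCC/C=C/C#C | intermediate
11 | methyl (5E)-8-[3-bromo-5-(oct-2-yn-1-yl)furan-2-yl]oct-5-en-7-ynoate | CCCCCC#CCc1cc(Br)c(o1)C#C/C=C/CCCC(=O)OC | intermediate
12 | methyl (5E,7Z)-8-[3-bromo-5-[(2Z)-oct-2-en-1-yl]furan-2-yl]octa-5,7-dienoate | CCCCC/C=C\Cc1cc(Br)c(o1)/C=C\C=C\CCCC(=O)OC | intermediate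
13 | methyl (5E,7Z)-8-[6-bromo-4-[(2Z)-oct-2-en-1-yl]-2,3,7-trioxabicyclo[2.2.1]hept-5-en-1-yl]octa-5,7-dienoate (racemic at the bridgeheads) | CCCCC/C=C\CC12OOC(O1)(/C=C\C=C\CCCC(=O)OC)C(Br)=C2 | intermediate
14 | methyl (5E,7Z,10E,14Z)-10-bromo-9,12-dioxoicosa-5,7,10,14-tetraenoate (C9 and C12 cis across C10=C11) | CCCCC/C=C\CC(=O)/C=C(Br)\C(=O)/C=C\C=C\CCCC(=O)OC | intermediate
15 | methyl 4-{6-[(1E,5Z)-1-bromo-3-oxoundeca-1,5-dien-1-yl]-2H-pyran-2-yl}butanoate (both epimers at the pyran sp3 carbon, interconverting) | CCCCC/C=C\CC(=O)/C=C(Br)\C1=CC=CC(CCCC(=O)OC)O1 | intermediate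
16 | methyl 4-{(5R)-7-bromo-5-hydroxy-5-[(2Z)-oct-2-en-1-yl]-2,5-dihydrocyclopenta[b]pyran-2-yl}butanoate (either configuration at the pyran sp3 carbon) | CCCCC/C=C\C[C@@]1(O)C=C(Br)C2=C1C=CC(CCCC(=O)OC)O2 | intermediate
17 | methyl (5E,7Z)-7-[(2R)-4-bromo-2-hydroxy-2-[(2Z)-oct-2-en-1-yl]-5-oxocyclopent-3-en-1-ylidene]hept-5-enoate | CCCCC/C=C\C[C@@]1(O)C=C(Br)C(=O)/C1=C\C=C\CCCC(=O)OC | target

**Totals**

Total step count: 6. Longest linear sequence: 5 steps (from 1 through steps 1, 3, 4, 5, 6, or from 5 through steps 2, 3, 4, 5, 6). No protecting groups are used.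

**Steps most likely to fail**

Step 6 (most likely). The cascade is unproven as a whole. The cis-enedione can drift to the trans isomer under acid, which cannot close. The skipped 14Z alkene can move into conjugation with the C12 ketone. The level and sense of asymmetric induction are unknown. The fallback replaces the cascade by a Piancatelli rearrangement of a furyl carbinol and a Z-selective olefination; it sets out from 4 and 7 and comes back to the route at 17. Bromine–lithium exchange at C2 of 4 (n-BuLi, THF, −78 °C) gives [3-bromo-5-(oct-2-yn-1-yl)furan-2-yl]lithium F1, which with DMF gives 3-bromo-5-(oct-2-yn-1-yl)furan-2-carbaldehyde F2. Addition of bis(2,2,2-trifluoroethyl) phosphite (Et3N) gives bis(2,2,2-trifluoroethyl) {[3-bromo-5-(oct-2-yn-1-yl)furan-2-yl](hydroxy)methyl}phosphonate F3. Semihydrogenation as in step 4 gives bis(2,2,2-trifluoroethyl) {[3-bromo-5-[(2Z)-oct-2-en-1-yl]furan-2-yl](hydroxy)methyl}phosphonate F4. Piancatelli rearrangement in wet solvent gives bis(2,2,2-trifluoroethyl) [(5R)-3-bromo-5-hydroxy-5-[(2Z)-oct-2-en-1-yl]-2-oxocyclopent-3-en-1-yl]phosphonate F5; this uses the chiral acid of step 6, or Dy(OTf)3 followed by separation of the enantiomers on a chiral stationary phase. Reductive carbonylation of 7 (CO, Bu3SnH, Pd(PPh3)4) gives methyl (5E)-7-oxohept-5-enoate F6. Still–Gennari olefination of F5 with F6 (KN(SiMe3)2, 18-crown-6, THF, −78 °C) places C6 cis to the ketone and gives 17.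

Step 5. Singlet oxygen must choose the bromofuran over the (Z,E)-diene and the skipped alkene, and 14 is sensitive to light and to nucleophiles, Me2S included. The fallback replaces cycloaddition and reduction by a two-electron oxidative methoxylation that gives a storable latent enedione; it sets out from 12 and comes back at 14. NBS, NaHCO3, MeOH/THF, −40 °C converts 12 into methyl (5E,7Z)-8-[3-bromo-2,5-dimethoxy-5-[(2Z)-oct-2-en-1-yl]-2,5-dihydrofuran-2-yl]octa-5,7-dienoate F7. Mild wet acid (oxalic acid on SiO2, or one equivalent of water under the step 6 conditions) then unmasks 14 just before or inside step 6.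

Step 4. Two different alkynes must be reduced in one operation, and the furan-conjugated (Z,E)-diene can over-reduce or isomerise on palladium. The fallback hydrogenates only the isolated alkyne and brings the 7Z alkene in from a Z-configured two-carbon linchpin; it sets out from 4 and 7 and comes back at 12. Semihydrogenation of 4 under the step 4 conditions gives 2,3-dibromo-5-[(2Z)-oct-2-en-1-yl]furan F8. Stille coupling of 7 with excess (Z)-1,2-bis(tributylstannyl)ethene (Pd(PPh3)4, CuI, DMF, 23 °C) gives methyl (5E,7Z)-8-(tributylstannyl)octa-5,7-dienoate F9. A second Stille coupling of F9 with F8 at the C2–Br bond (Pd(PPh3)4, CuI, DMF, 45 °C) gives 12 with retention of both alkene geometries.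

**Further compounds**

F1 | step 6 | [3-bromo-5-(oct-2-yn-1-yl)furan-2-yl]lithium | CCCCCC#CCc1cc(Br)c([Li])o1
F2 | step 6 | 3-bromo-5-(oct-2-yn-1-yl)furan-2-carbaldehyde | CCCCCC#CCc1cc(Br)c(C=O)o1
F3 | step 6 | bis(2,2,2-trifluoroethyl) {[3-bromo-5-(oct-2-yn-1-yl)furan-2-yl](hydroxy)methyl}phosphonate | CCCCCC#CCc1cc(Br)c(o1)C(O)P(=O)(OCC(F)(F)F)OCC(F)(F)F
F4 | step 6 | bis(2,2,2-trifluoroethyl) {[3-bromo-5-[(2Z)-oct-2-en-1-yl]furan-2-yl](hydroxy)methyl}phosphonate | CCCCC/C=C\Cc1cc(Br)c(o1)C(O)P(=O)(OCC(F)(F)F)OCC(F)(F)F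
F5 | step 6 | bis(2,2,2-trifluoroethyl) [(5R)-3-bromo-5-hydroxy-5-[(2Z)-oct-2-en-1-yl]-2-oxocyclopent-3-en-1-yl]phosphonate | CCCCC/C=C\C[C@@]1(O)C=C(Br)C(=O)C1P(=O)(OCC(F)(F)F)OCC(F)(F)F
F6 | step 6 | methyl (5E)-7-oxohept-5-enoate | COC(=O)CCC/C=C/C=O
F7 | step 5 | methyl (5E,7Z)-8-[3-bromo-2,5-dimethoxy-5-[(2Z)-oct-2-en-1-yl]-2,5-dihydrofuran-2-yl]octa-5,7-dienoate | CCCCC/C=C\CC1(OC)OC(OC)(/C=C\C=C\CCCC(=O)OC)C(Br)=C1
F8 | step 4 | 2,3-dibromo-5-[(2Z)-oct-2-en-1-yl]furan | CCCCC/C=C\Cc1cc(Br)c(Br)o1
F9 | step 4 | methyl (5E,7Z)-8-(tributylstannyl)octa-5,7-dienoate | COC(=O)CCC/C=C/C=C\[Sn](CCCC)(CCCC)CCCC
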